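Locants: ring A (guaiacyl) sits on C7 and ring B (3-hydroxy-4,5-dimethoxyphenyl) on C7'. The bridgeheads are C8 and C8', the ethers are C7-O-C9' and C7'-O-C9, and the target is (7S,8R,7'S,8'R) with both aryl groups on the convex face.
Cuts: first the two phenol benzyl ethers; then the C9'-O bond, since ring C7-O-C9'-C8'-C8 is carried as a lactone (C9' = carbonyl) with a sacrificial CO2Me on C8'; then C7'-C8' and C9-O together; last the cyclopropane bonds C8'-C8 and C8'-C9.
Enabling feature: ring C7'-O-C9-C8-C8' is the C=O of the ring B aldehyde slotted into a C9-C8' bond. Such a bond can exist for a time as the CH2-C(acceptor)2 edge of a cyclopropane (C8, C8', C9) fused to the lactone ring.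
Forward order: vinyl addition makes C7-C8, carbenoid addition makes the lactone ring and the cyclopropane together, and aldehyde insertion makes ring C7'-O-C9-C8-C8'. Ester loss, reduction and etherification then turn the lactone into the second tetrahydrofuran ring.
Stereochemistry: C7 comes from a Sharpless kinetic resolution and C8 is relayed from C7 in the cyclopropanation. C8' and C7' follow from the geometry of the ring closure in the insertion, and C8'-H after ester loss is forced cis by the bicycle.

Key step: step 7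

Remark: compounds 1, 2, 5 and 9 are taken as catalogue chemicals, and all intermediates keep the lignan locants of the target.

Step 1
Reactants: 1 4-(benzyloxy)-3-methoxybenzaldehyde; 2 vinylmagnesium bromide
Product: 3 racemic 1-[4-(benzyloxy)-3-methoxyphenyl]prop-2-en-1-ol
Conditions: THF, 0 °C; then aq NH4Cl
Reagents that add atoms: none
Why: Grignard 1,2-addition to a non-enolisable aromatic aldehyde forms C7-C8 cleanly; C7 arises racemic and is sorted out in step 2.

Step 2
Reactants: 3 racemic 1-[4-(benzyloxy)-3-methoxyphenyl]prop-2-en-1-ol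
Product: 4 (S)-1-[4-(benzyloxy)-3-methoxyphenyl]prop-2-en-1-ol
Conditions: Ti(OiPr)4 (0.15 equiv), L-(+)-DIPT (0.2 equiv), t-BuOOH (0.6 equiv), 4 Å MS, CH2Cl2, -20 °C
Reagents that add atoms: none
Why: Sharpless kinetic resolution of a secondary allylic alcohol: with L-(+)-DIPT the (R)-enantiomer is epoxidised much faster, so the reaction stopped just beyond half conversion should leave the (S)-alcohol, whose C7 is that of the target, in high enantiomeric purity.

Step 3
Reactants: 4 (S)-1-[4-(benzyloxy)-3-methoxyphenyl]prop-2-en-1-ol; 5 methyl malonyl chloride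
Product: 6 methyl (S)-1-[4-(benzyloxy)-3-methoxyphenyl]prop-2-en-1-yl malonate
Conditions: pyridine, CH2Cl2, 0 °C
Reagents that add atoms: none
Why: Acylation of the alcohol by the acid chloride under mild base does not touch the C7-O bond, so C7 is retained and the acid-labile, electron-rich allylic benzylic system is not ionised.

Step 4
Reactants: 6 methyl (S)-1-[4-(benzyloxy)-3-methoxyphenyl]prop-2-en-1-yl malonate
Product: 7 methyl (S)-1-[4-(benzyloxy)-3-methoxyphenyl]prop-2-en-1-yl 2-diazomalonate
Conditions: p-ABSA, Et3N, MeCN, 0 °C to rt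
Reagents that add atoms: 4-acetamidobenzenesulfonyl azide (p-ABSA), CC(=O)Nc1ccc(cc1)S(=O)(=O)N=[N+]=[N-]
Why: Regitz diazo transfer to the doubly activated methylene of a malonate needs only an amine base and leaves the allylic ester and C7 alone.

Step 5
Reactants: 7 methyl (S)-1-[4-(benzyloxy)-3-methoxyphenyl]prop-2-en-1-yl 2-diazomalonate
Product: 8 methyl (1R,4S,5S)-4-[4-(benzyloxy)-3-methoxyphenyl]-2-oxo-3-oxabicyclo[3.1.0]hexane-1-carboxylate
Conditions: Cu(acac)2 (5 mol %), toluene, 110 °C, slow addition of 7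
Reagents that add atoms: none
Why: Intramolecular carbenoid cyclopropanation of an allyl diazomalonate: the short tether permits only the cis-fused 3-oxabicyclo[3.1.0]hexanone, and in the folded transition state the C7-H bond rather than ring A eclipses the vinyl group, so that ring A should end on the convex side, trans to the new CH2 (C9), which relays C7 to C8 and C8'.

Step 6
Reactants: 9 3-hydroxy-4,5-dimethoxybenzaldehyde
Product: 10 3-(benzyloxy)-4,5-dimethoxybenzaldehyde
Conditions: BnBr, K2CO3, DMF, rt
Reagents that add atoms: benzyl bromide, BrCc1ccccc1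
Why: Williamson etherification of the only phenol; the benzyl ether matches that of ring A so that both fall in one final operation.

Step 7
Reactants: 8 methyl (1R,4S,5S)-4-[4-(benzyloxy)-3-methoxyphenyl]-2-oxo-3-oxabicyclo[3.1.0]hexane-1-carboxylate; 10 3-(benzyloxy)-4,5-dimethoxybenzaldehyde
Product: 13 methyl (1S,4S,5R,8R)-4-[4-(benzyloxy)-3-methoxyphenyl]-8-[3-(benzyloxy)-4,5-dimethoxyphenyl]-2-oxo-3,7-dioxabicyclo[3.3.0]octane-1-carboxylate, via iodomagnesium enolate 11 (not isolated), via iodomagnesium aldolate 12 (not isolated)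
Conditions: MgI2 (1.2 equiv), 10 (1.5 equiv), THF, 65 °C
Reagents that add atoms: none
Why: Mg2+ binds the lactone and ester carbonyl groups of 8 and iodide opens the three-membered ring by SN2 attack at its CH2 (C9), which breaks C9-C8' and gives the chelated malonate-type enolate 11; 11 adds to aldehyde 10 (bond C7'-C8') and the aldolate oxygen of 12 expels the primary iodide (bond C9-O), which returns MgI2. The closest known reactions are the iodide-induced ring-opening aldol of acceptor cyclopropanes (MgI2, Et2AlI or TiCl4 with n-Bu4NI) with later etherification of the iodo aldol, the MgI2 ring expansion of methylenecyclopropyl amides with aldehydes to tetrahydrofurans, and the MgI2-mediated union of cyclopropane-1,1-diesters with imines to pyrrolidines. The only ring formed, C7'-O-C9-C8-C8', closes by a 5-exo-tet Williamson displacement. C8' is fixed by the geometry of that closure: the aldol addition of the stabilised enolate is reversible on either face, only the adduct that has C7' cis to the CH2I arm on C8 can line up for the displacement, and this irreversible exit drains the equilibrium into the cis-fused bicycle while C7 and C8 stay as they are. C7' is chosen in the same Curtin-Hammett situation, since the closure that keeps ring B on the convex face, away from the lactone ring, is the less crowded one. The step needs iodide attack at C9 and not at the C8 methine, which is secured by the primary against secondary, branched character of the two carbons and by the better overlap of the exocyclic C9-C8' bond with both carbonyl groups, and aldehyde 10 is a fair acceptor because its two meta oxygens and its twisted para methoxy group give little net donation.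

Step 8
Reactants: 13 methyl (1S,4S,5R,8R)-4-[4-(benzyloxy)-3-methoxyphenyl]-8-[3-(benzyloxy)-4,5-dimethoxyphenyl]-2-oxo-3,7-dioxabicyclo[3.3.0]octane-1-carboxylate
Product: 15 (1S,4S,5R,8S)-4-[4-(benzyloxy)-3-methoxyphenyl]-8-[3-(benzyloxy)-4,5-dimethoxyphenyl]-3,7-dioxabicyclo[3.3.0]octan-2-one, via lithium carboxylate 14 (not isolated)
Conditions: LiCl (3 equiv), H2O (3 equiv), DMSO, 140 °C
Reagents that add atoms: none
Why: Krapcho dealkoxycarbonylation: chloride takes the ester methyl group by SN2, carboxylate 14 loses CO2 because it is beta to the lactone carbonyl, and the resulting lactone enolate can be protonated at C8' only from the convex face because a trans-fused bicyclo[3.3.0]octane is out of reach, while expulsion of the C7' oxygen would be a poorly aligned reverse 5-endo-trig process.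

Step 9
Reactants: 15 (1S,4S,5R,8S)-4-[4-(benzyloxy)-3-methoxyphenyl]-8-[3-(benzyloxy)-4,5-dimethoxyphenyl]-3,7-dioxabicyclo[3.3.0]octan-2-one
Product: 16 (S)-[4-(benzyloxy)-3-methoxyphenyl]{(3R,4R,5S)-5-[3-(benzyloxy)-4,5-dimethoxyphenyl]-4-(hydroxymethyl)tetrahydrofuran-3-yl}methanol
Conditions: LiAlH4, THF, 0 °C to rt; then H2O
Reagents that add atoms: none
Why: LiAlH4 reduces the lactone to the primary C9' alcohol and the benzylic C7 alcohol without breaking any bond to a stereocentre, and the ethers survive.

Step 10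
Reactants: 16 (S)-[4-(benzyloxy)-3-methoxyphenyl]{(3R,4R,5S)-5-[3-(benzyloxy)-4,5-dimethoxyphenyl]-4-(hydroxymethyl)tetrahydrofuran-3-yl}methanol
Product: 18 (1R,2S,5R,6S)-2-[4-(benzyloxy)-3-methoxyphenyl]-6-[3-(benzyloxy)-4,5-dimethoxyphenyl]-3,7-dioxabicyclo[3.3.0]octane, via primary mesylate 17 (not isolated)
Conditions: MsCl (1.1 equiv), Et3N, CH2Cl2, 0 °C to rt
Reagents that add atoms: none
Why: The primary alcohol is sulfonylated first and the C7 hydroxyl closes the ring by a 5-exo-tet Williamson displacement at C9' with C7 retained; should C7 ionise instead, capture of the benzylic cation by the C9' oxygen leads to the same isomer with ring A exo.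

Step 11
Reactants: 18 (1R,2S,5R,6S)-2-[4-(benzyloxy)-3-methoxyphenyl]-6-[3-(benzyloxy)-4,5-dimethoxyphenyl]-3,7-dioxabicyclo[3.3.0]octane
Product: 19 (1R,2S,5R,6S)-2-(4-hydroxy-3-methoxyphenyl)-6-(3-hydroxy-4,5-dimethoxyphenyl)-3,7-dioxabicyclo[3.3.0]octane (CNP0324902.1)
Conditions: H2 (1 atm), 10% Pd/C, EtOAc, rt, stopped after 2 equiv H2
Reagents that add atoms: none
Why: Catalytic hydrogenolysis cleaves aryl benzyl ethers, which release a phenol, much faster than the two ring C-O bonds at C7 and C7', so interruption after two equivalents of H2 should give the free bisphenol with all four stereocentres intact.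

Compound list
1 | 4-(benzyloxy)-3-methoxybenzaldehyde | COc1cc(C=O)ccc1OCc1ccccc1 | starting material
2 | vinylmagnesium bromide | C=C[Mg]Br | starting material
3 | racemic 1-[4-(benzyloxy)-3-methoxyphenyl]prop-2-en-1-ol | C=CC(O)c1ccc(OCc2ccccc2)c(OC)c1 | intermediate
4 | (S)-1-[4-(benzyloxy)-3-methoxyphenyl]prop-2-en-1-ol | C=C[C@H](O)c1ccc(OCc2ccccc2)c(OC)c1 | intermediate
5 | methyl malonyl chloride (methyl 3-chloro-3-oxopropanoate) | COC(=O)CC(=O)Cl | starting material
6 | methyl (S)-1-[4-(benzyloxy)-3-methoxyphenyl]prop-2-en-1-yl malonate | C=C[C@H](OC(=O)CC(=O)OC)c1ccc(OCc2ccccc2)c(OC)c1 | intermediate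
7 | methyl (S)-1-[4-(benzyloxy)-3-methoxyphenyl]prop-2-en-1-yl 2-diazomalonate | C=C[C@H](OC(=O)C(=[N+]=[N-])C(=O)OC)c1ccc(OCc2ccccc2)c(OC)c1 | intermediate
8 | methyl (1R,4S,5S)-4-[4-(benzyloxy)-3-methoxyphenyl]-2-oxo-3-oxabicyclo[3.1.0]hexane-1-carboxylate (ring A trans to the cyclopropane CH2) | COC(=O)[C@@]12C[C@@H]1[C@@H](c1ccc(OCc3ccccc3)c(OC)c1)OC2=O | intermediate
9 | 3-hydroxy-4,5-dimethoxybenzaldehyde | COc1cc(C=O)cc(O)c1OC | starting material
10 | 3-(benzyloxy)-4,5-dimethoxybenzaldehyde | COc1cc(C=O)cc(OCc2ccccc2)c1OC | intermediate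
11 | iodomagnesium enolate of methyl (4S,5S)-5-[4-(benzyloxy)-3-methoxyphenyl]-4-(iodomethyl)-2-oxotetrahydrofuran-3-carboxylate (CH2I trans to ring A) | COC(=O)C1=C(O[Mg]I)O[C@H](c2ccc(OCc3ccccc3)c(OC)c2)[C@H]1CI | intermediate
12 | iodomagnesium aldolate, methyl (3S,4S,5S)-3-{(R)-[3-(benzyloxy)-4,5-dimethoxyphenyl](iodomagnesiooxy)methyl}-5-[4-(benzyloxy)-3-methoxyphenyl]-4-(iodomethyl)-2-oxotetrahydrofuran-3-carboxylate (C7' cis to CH2I) | COC(=O)[C@]1([C@H](O[Mg]I)c2cc(OC)c(OC)c(OCc3ccccc3)c2)C(=O)O[C@H](c2ccc(OCc3ccccc3)c(OC)c2)[C@H]1CI | intermediate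
13 | methyl (1S,4S,5R,8R)-4-[4-(benzyloxy)-3-methoxyphenyl]-8-[3-(benzyloxy)-4,5-dimethoxyphenyl]-2-oxo-3,7-dioxabicyclo[3.3.0]octane-1-carboxylate (cis-fused, both aryl groups exo, CO2Me on C8') | COc1cc([C@H]2OC[C@H]3[C@]2(C(=O)OC)C(=O)O[C@@H]3c2ccc(OCc4ccccc4)c(OC)c2)cc(OCc2ccccc2)c1OC | intermediate
14 | lithium carboxylate derived from 13 (CO2Li on C8') | COc1cc([C@H]2OC[C@H]3[C@]2(C(=O)[O-])C(=O)O[C@@H]3c2ccc(OCc4ccccc4)c(OC)c2)cc(OCc2ccccc2)c1OC.[Li+] | intermediate
15 | (1S,4S,5R,8S)-4-[4-(benzyloxy)-3-methoxyphenyl]-8-[3-(benzyloxy)-4,5-dimethoxyphenyl]-3,7-dioxabicyclo[3.3.0]octan-2-one | COc1cc([C@H]2OC[C@H]3[C@@H]2C(=O)O[C@@H]3c2ccc(OCc4ccccc4)c(OC)c2)cc(OCc2ccccc2)c1OC | intermediate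
16 | (S)-[4-(benzyloxy)-3-methoxyphenyl]{(3R,4R,5S)-5-[3-(benzyloxy)-4,5-dimethoxyphenyl]-4-(hydroxymethyl)tetrahydrofuran-3-yl}methanol | COc1cc([C@H]2OC[C@H]([C@H](O)c3ccc(OCc4ccccc4)c(OC)c3)[C@@H]2CO)cc(OCc2ccccc2)c1OC | intermediate
17 | primary (C9') methanesulfonate of 16 | COc1cc([C@H]2OC[C@H]([C@H](O)c3ccc(OCc4ccccc4)c(OC)c3)[C@@H]2COS(C)(=O)=O)cc(OCc2ccccc2)c1OC | intermediate
18 | (1R,2S,5R,6S)-2-[4-(benzyloxy)-3-methoxyphenyl]-6-[3-(benzyloxy)-4,5-dimethoxyphenyl]-3,7-dioxabicyclo[3.3.0]octane | COc1cc([C@H]2OC[C@H]3[C@@H]2CO[C@@H]3c2cc(OCc3ccccc3)c(OC)c(OC)c2)ccc1OCc1ccccc1 | intermediate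
19 | (1R,2S,5R,6S)-2-(4-hydroxy-3-methoxyphenyl)-6-(3-hydroxy-4,5-dimethoxyphenyl)-3,7-dioxabicyclo[3.3.0]octane, (7S,8R,7'S,8'R) | COc1cc([C@H]2OC[C@H]3[C@@H]2CO[C@@H]3c2cc(O)c(OC)c(OC)c2)ccc1O | target

Total step count: 11. Longest linear sequence: 10 steps (steps 1 to 5 and 7 to 11).

Steps most likely to fail

**Step 7.** Two things may go wrong.
- The aldol equilibrium of the stabilised enolate may lie so far on the side of 11 and 10 that closure of 12 cannot compete with reclosure of 11 to 8.
- The closure may discriminate poorly between the two faces at C7'.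

The fallback sets out from 4, 10 and 2 and comes back at 18. It builds the bicycle by a radical sequence instead of a polar one. Addition of 2 to 10 gives racemic 1-[3-(benzyloxy)-4,5-dimethoxyphenyl]prop-2-en-1-ol F1. PBr3 in Et2O at 0 °C converts it with allylic transposition into 1-(benzyloxy)-5-[(E)-3-bromoprop-1-en-1-yl]-2,3-dimethoxybenzene F2.

Alcohol 4 is epoxidised under Sharpless conditions with D-(-)-DIPT, for which it is the fast-reacting enantiomer. This gives (R)-[4-(benzyloxy)-3-methoxyphenyl][(S)-oxiran-2-yl]methanol F3. NaH in THF joins F3 and F2 to the cinnamyl epoxy ether F4.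

Cp2TiCl (trivalent titanium, made from Cp2TiCl2 and Zn) opens the oxirane homolytically to the C8 radical. A chair-like 5-exo-trig addition to the cinnamyl double bond forms C8-C8', with ring A trans to C9 and C9 cis to C7'. Iodine turns the benzylic titanium species into the benzylic iodide F5. The C9 oxygen then displaces iodide to give 18 with ring B exo. Steps 8 to 10 are then not needed.

**Step 5.** The carbenoid may be diverted into addition to the electron-rich ring A or into dimerisation. The folded transition state may also show only a weak preference for ring A on the convex side.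

The fallback sets out from 6 and comes back at 8. It replaces the carbenoid by a radical cyclisation followed by an alkylation. Deprotonation of 6 with NaH and treatment with NIS gives the iodomalonate F6. Iodine atom transfer cyclisation (Et3B, air, benzene) closes the lactone in the 5-exo mode to methyl (4S,5S)-5-[4-(benzyloxy)-3-methoxyphenyl]-4-(iodomethyl)-2-oxotetrahydrofuran-3-carboxylate F7. The CH2I group ends trans to ring A, as expected for a substituent next to the accepting double bond. DBU in CH2Cl2 then closes the three-membered ring by 3-exo-tet alkylation of the malonate carbon, which can give only the cis-fused 8.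

**Step 8.** At 140 °C, chloride or simple ionisation may cleave the electron-rich benzylic acyl C7-O bond. The free lactone enolate may also expel the C7' oxygen and open the new ring.

The fallback sets out from 13 and comes back at 15. It avoids both the heat and the enolate. LiI in refluxing EtOAc removes the methyl group well below the decarboxylation temperature, by way of 14, and acidification gives the bridgehead carboxylic acid F8. DCC and 1-hydroxypyridine-2(1H)-thione convert it in the dark into the Barton ester F9. Irradiation with t-BuSH at rt (Barton reductive decarboxylation) produces the C8' radical, which takes hydrogen from the thiol on the convex face to give cis-fused 15.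

Further compounds
F1 | step 7 | racemic 1-[3-(benzyloxy)-4,5-dimethoxyphenyl]prop-2-en-1-ol | C=CC(O)c1cc(OC)c(OC)c(OCc2ccccc2)c1
F2 | step 7 | 1-(benzyloxy)-5-[(E)-3-bromoprop-1-en-1-yl]-2,3-dimethoxybenzene | BrC/C=C/c1cc(OC)c(OC)c(OCc2ccccc2)c1
F3 | step 7 | (R)-[4-(benzyloxy)-3-methoxyphenyl][(S)-oxiran-2-yl]methanol | O[C@H](c1ccc(OCc2ccccc2)c(OC)c1)[C@@H]1CO1
F4 | step 7 | cinnamyl epoxy ether, (S)-2-{(R)-[4-(benzyloxy)-3-methoxyphenyl][(E)-3-(3-(benzyloxy)-4,5-dimethoxyphenyl)prop-2-en-1-yloxy]methyl}oxirane | COc1cc(/C=C/CO[C@H](c2ccc(OCc3ccccc3)c(OC)c2)[C@@H]2CO2)cc(OCc2ccccc2)c1OC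
F5 | step 7 | benzylic iodide, {(2S,3R,4R)-2-[4-(benzyloxy)-3-methoxyphenyl]-4-{[3-(benzyloxy)-4,5-dimethoxyphenyl](iodo)methyl}tetrahydrofuran-3-yl}methanol (C7' not defined) | OC[C@@H]1[C@@H](c2ccc(OCc3ccccc3)c(OC)c2)OC[C@@H]1C(I)c1cc(OC)c(OC)c(OCc2ccccc2)c1
F6 | step 5 | methyl (S)-1-[4-(benzyloxy)-3-methoxyphenyl]prop-2-en-1-yl 2-iodomalonate | C=C[C@H](OC(=O)C(I)C(=O)OC)c1ccc(OCc2ccccc2)c(OC)c1
F7 | step 5 | methyl (4S,5S)-5-[4-(benzyloxy)-3-methoxyphenyl]-4-(iodomethyl)-2-oxotetrahydrofuran-3-carboxylate (C3 epimers) | COC(=O)C1C(=O)O[C@H](c2ccc(OCc3ccccc3)c(OC)c2)[C@H]1CI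
F8 | step 8 | bridgehead carboxylic acid corresponding to 13 (CO2H on C8') | COc1cc([C@H]2OC[C@H]3[C@]2(C(=O)O)C(=O)O[C@@H]3c2ccc(OCc4ccccc4)c(OC)c2)cc(OCc2ccccc2)c1OC
F9 | step 8 | Barton ester, 2-thioxopyridin-1(2H)-yl ester of F8 | COc1cc([C@H]2OC[C@H]3[C@]2(C(=O)On2ccccc2=S)C(=O)O[C@@H]3c2ccc(OCc4ccccc4)c(OC)c2)cc(OCc2ccccc2)c1OC
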